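Decalin numbering used throughout: C1 (methyl, arylmethyl), C2 (CHMe), C3, C4, C4a (angular methyl), C5 (acid chain), C6 (isopropylidene), C7, C8, C8a (H); ring B = C1–C4, C4a, C8a; ring A = C4a, C5–C8, C8a.
Enabling feature: H-8a and the 4a-methyl are trans, and C8a and C4a each carry one ring A bond (C8a–C8, C4a–C5); this is what anti addition of a carbon nucleophile and a carbon electrophile across the C4a=C8a bond of a ring B 2-methylcyclohexenone leaves behind.
Cuts (retro): quinone to dimethoxyarene; C6=CMe2 and C5–chain back to C6 and C5 enol triflates; C6=C7 (metathesis); C8a–C8 and C4a–C5 together (conjugate allylation–aldol); C2–CH3 (cuprate); C1–C2 and C4a=C8a (Michael/aldol annulation); aryl–CH2 (Heck).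
Forward order: arene, aldehyde, ring B enone, allyl and hydroxyallyl arms, ring A by ring-closing metathesis, C2 methyl and C4 deoxygenation, C5 chain, C6 isopropylidene, acid, quinone.
Stereochemistry: C1 from the organocatalytic annulation; C8a by allylation anti to the C1 arylmethyl group; C4a by aldol anti to the new allyl group; C2 by axial cuprate addition anti to the axial C1 methyl; C5 by hydroboration on the face opposite the 4a-methyl.

Key step: step 5

Remarks on the chemistry
- Convention: β is the face of H-8a and of the C1 arylmethyl group, α the face of the 1- and 4a-methyl groups; Ar = 2,5-dimethoxy-3-methylphenyl.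
- Assumption: the L-proline-derived sulfonamide of step 4 is taken to give the (R) quaternary centre (enone delivered to the enamine face syn to the acidic N–H, arylmethyl trans to nitrogen); if the sense is opposite, the D-proline-derived catalyst is used.
- Assumption: the carbinol carbon of 12 is drawn S; either epimer serves, because this carbon becomes a ketone in step 12.

Step 1
Reactants: 1 4-methoxy-2-methylphenol
Product: 2 2-iodo-4-methoxy-6-methylphenol
Conditions: N-iodosuccinimide, TsOH (cat.), MeCN, 0 °C to rt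
Reagents that add atoms: N-iodosuccinimide, O=C1CCC(=O)N1I
Why: Electrophilic aromatic iodination is steered by the free hydroxyl group to its only open ortho position, since the para position and the other ortho position carry methoxy and methyl.

Step 2
Reactants: 2 2-iodo-4-methoxy-6-methylphenol
Product: 3 1-iodo-2,5-dimethoxy-3-methylbenzene
Conditions: MeI, K2CO3, acetone, reflux
Reagents that add atoms: iodomethane, CI
Why: Williamson O-methylation of the phenoxide gives the hydroquinone dimethyl ether that is carried to the last step.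

Step 3
Reactants: 3 1-iodo-2,5-dimethoxy-3-methylbenzene; 4 2-methylprop-2-en-1-ol
Product: 5 3-(2,5-dimethoxy-3-methylphenyl)-2-methylpropanal (racemic)
Conditions: Pd(OAc)2 (5 mol%), Bu4NCl, NaHCO3, DMF, 50 °C
Reagents that add atoms: none
Why: In this Heck arylation of an allylic alcohol the aryl group adds to the terminal alkene carbon and β-hydride elimination toward the carbinol carbon gives an enol that tautomerises to the saturated aldehyde; its stereocentre is erased in the next step, so the racemate suffices.

Step 4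
Reactants: 5 3-(2,5-dimethoxy-3-methylphenyl)-2-methylpropanal; 6 pent-1-en-3-one
Product: 8 (R)-4-(2,5-dimethoxy-3-methylbenzyl)-2,4-dimethylcyclohex-2-en-1-one, via keto aldehyde 7 (not isolated)
Conditions: (S)-N-(4-dodecylphenylsulfonyl)pyrrolidine-2-carboxamide (20 mol%), 6 (1.5 equiv), ClCH2CH2Cl, rt; then KOH, EtOH, 0 °C to rt
Reagents that add atoms: none
Why: The chiral secondary amine forms the enamine of the α-branched aldehyde and its acidic sulfonamide N–H guides the vinyl ketone to one enamine face, so the Michael addition should set the quaternary centre (C1), and base then closes ring B by intramolecular aldol condensation onto the non-enolisable aldehyde (Robinson-type annulation).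

Step 5
Reactants: 8 (R)-4-(2,5-dimethoxy-3-methylbenzyl)-2,4-dimethylcyclohex-2-en-1-one; 9 allyltrimethylsilane; 10 acrolein
Product: 12 (2R,3R,4R)-3-allyl-4-(2,5-dimethoxy-3-methylbenzyl)-2-[(S)-1-hydroxyallyl]-2,4-dimethylcyclohexan-1-one, via trichlorotitanium enolate 11 (not isolated)
Conditions: TiCl4 (1.2 equiv), 9 (1.2 equiv), CH2Cl2, −78 °C; then 10 (3 equiv), −78 °C; aq NaHCO3
Reagents that add atoms: titanium tetrachloride, Cl[Ti](Cl)(Cl)Cl (in intermediate 11 only)
Why: TiCl4 binds the enone carbonyl, the γ-carbon of allyltrimethylsilane adds to the β-carbon C8a with loss of the silyl group as Me3SiCl, and the tetrasubstituted trichlorotitanium enolate 11, formed at C4/C4a only, then adds 1,2 to acrolein, so that C8a–C8 and C4a–C5 are made in one flask. The closest known reaction type is the Hosomi–Sakurai conjugate allylation of cyclic enones with aldol capture of the titanium enolate by an aldehyde; no ring closes here, the two arms being joined later by metathesis. C8a should be set by axial attack on the half-chair that places the larger arylmethyl group of the quaternary C1 pseudoaxial and anti to the incoming allylsilane, so the centre made in step 4 controls it. C4a should be set by the new allyl group, which is pseudoaxial to avoid allylic strain with the enolate methyl and sends acrolein to the opposite face, giving the trans relation of the arms that later becomes the trans ring fusion; the carbinol carbon is not controlled and is erased in step 12. The step needs conjugate rather than carbonyl allylation (soft allylsilane on the Lewis acid-bound enone), aldol at C4a rather than C3 (the enolate is generated regiospecifically and does not equilibrate at −78 °C) and little allylation of acrolein (acrolein is added only after the enone is consumed and the silane is kept near one equivalent).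

Step 6
Reactants: 12 (2R,3R,4R)-3-allyl-4-(2,5-dimethoxy-3-methylbenzyl)-2-[(S)-1-hydroxyallyl]-2,4-dimethylcyclohexan-1-one
Product: 13 tert-butyldimethylsilyl ether of 12
Conditions: tBuMe2SiOTf, 2,6-lutidine, CH2Cl2, −78 to 0 °C
Reagents that add atoms: tert-butyldimethylsilyl trifluoromethanesulfonate, CC(C)(C)[Si](C)(C)OS(=O)(=O)C(F)(F)F
Why: Silylation of the hindered secondary alcohol with a silyl triflate blocks retro-aldol cleavage of the β-hydroxy ketone in the basic steps that follow.

Step 7
Reactants: 13 tert-butyldimethylsilyl ether of 12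
Product: 14 trans-fused bicyclic ketone (C4=O; C6=C7; 5β-OSiMe2tBu; 1β-CH2Ar; 1α-Me; 4aα-Me; 8aβ-H)
Conditions: second-generation Grubbs catalyst (5 mol%), CH2Cl2, 40 °C
Reagents that add atoms: none
Why: Ring-closing metathesis of the 1,7-diene forms the cyclohexene ring A with loss of ethene, and because the two arms are trans on C8a and C4a only the trans-fused bicycle can result, with no stereocentre touched.

Step 8
Reactants: 14 trans-fused bicyclic ketone
Product: 16 bicyclic dienone (C2=C3–C4=O; C6=C7; other groups as in 14), via trimethylsilyl enol ether 15 (not isolated)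
Conditions: LiN(iPr)2, Me3SiCl, THF, −78 °C; then Pd(OAc)2 (1.1 equiv), MeCN, rt
Reagents that add atoms: chlorotrimethylsilane, C[Si](C)(C)Cl (in intermediate 15 only)
Why: Saegusa–Ito oxidation; the ketone can enolise only toward C3 because C4a is quaternary, and divalent palladium dehydrosilylates the silyl enol ether to the C2=C3 enone.

Step 9
Reactants: 16 bicyclic dienone
Product: 18 enol triflate (C3=C4–OSO2CF3; 2β-Me; C6=C7; other groups as in 14), via lithium enolate 17 (not isolated)
Conditions: Me2CuLi (from MeLi and CuI), Et2O, −20 to 0 °C; then PhN(SO2CF3)2, THF, 0 °C to rt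
Reagents that add atoms: lithium dimethylcuprate, [Li+].C[Cu-]C; N-phenylbis(trifluoromethanesulfonimide), O=S(=O)(N(c1ccccc1)S(=O)(=O)C(F)(F)F)C(F)(F)F
Why: Cuprate conjugate addition should deliver methyl to C2 axially on the β face, anti to the pseudoaxial 1α-methyl and along the path that leads straight to a chair enolate, and the regiodefined lithium enolate is then O-triflated with the N-aryl triflimide.

Step 10
Reactants: 18 enol triflate
Product: 19 trans-decalin silyl ether (5β-OSiMe2tBu; 2β-Me; 1β-CH2Ar; 1α-Me; 4aα-Me; 8aβ-H)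
Conditions: H2 (1 atm), PtO2, NaHCO3, EtOAc, rt
Reagents that add atoms: none
Why: Hydrogenolysis of the enol triflate C–O bond over platinum followed by alkene hydrogenation is a known way to deoxygenate a ketone through its enol triflate, and the same conditions saturate C6=C7 without creating a stereocentre.

Step 11
Reactants: 19 trans-decalin silyl ether
Product: 20 trans-decalin-5β-ol (2β-Me; 1β-CH2Ar; 1α-Me; 4aα-Me; 8aβ-H)
Conditions: Bu4NF, THF, 50 °C
Reagents that add atoms: none
Why: Fluoride cleaves the silicon–oxygen bond of the silyl ether and frees the secondary alcohol.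

Step 12
Reactants: 20 trans-decalin-5β-ol
Product: 21 trans-decalin-5-one (2β-Me; 1β-CH2Ar; 1α-Me; 4aα-Me; 8aβ-H)
Conditions: Dess–Martin periodinane, CH2Cl2, rt
Reagents that add atoms: none
Why: Oxidation of the secondary alcohol with the hypervalent iodine reagent gives the C5 ketone and removes the uncontrolled carbinol centre.

Step 13
Reactants: 21 trans-decalin-5-one
Product: 23 enol triflate (C5(OSO2CF3)=C6), via potassium enolate 22 (not isolated)
Conditions: KN(SiMe3)2, THF, −78 °C; then PhN(SO2CF3)2, −78 to 0 °C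
Reagents that add atoms: N-phenylbis(trifluoromethanesulfonimide), O=S(=O)(N(c1ccccc1)S(=O)(=O)C(F)(F)F)C(F)(F)F; potassium bis(trimethylsilyl)amide, [K+].C[Si](C)(C)[N-][Si](C)(C)C (potassium in intermediate 22 only)
Why: Enolate O-sulfonylation; the ketone can enolise only toward C6 because C4a is quaternary, so a single enol triflate is expected.

Step 14
Reactants: 23 enol triflate; 24 (3-ethoxy-3-oxopropyl)zinc bromide
Product: 25 ethyl 3-(octalin-5-yl)propanoate (C5=C6; 2β-Me; 1β-CH2Ar; 1α-Me; 4aα-Me; 8aβ-H)
Conditions: 24 (2.5 equiv), Pd(PPh3)4 (5 mol%), LiCl, THF, 60 °C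
Reagents that add atoms: none
Why: Negishi cross-coupling of the enol triflate with the ester-bearing alkylzinc reagent forms the C5–chain bond under neutral conditions that leave the ester intact.

Step 15
Reactants: 25 ethyl 3-(octalin-5-yl)propanoate
Product: 27 6β-hydroxy ester (5α-chain; 5β-H; 2β-Me; 1β-CH2Ar; 1α-Me; 4aα-Me; 8aβ-H), via alkylborane 26 (not isolated)
Conditions: BH3·THF, THF, 0 °C to rt; then H2O2, aq NaOAc, 0 °C to rt
Reagents that add atoms: hydrogen peroxide, OO; borane–tetrahydrofuran, B.C1CCOC1 (boron in intermediate 26 only)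
Why: Hydroboration–oxidation adds boron to the less substituted C6 and hydrogen to C5 in a syn fashion from the β face opposite the axial 4a-methyl, which should set C5 (H β, chain α), while borane reduces the ethyl ester far more slowly than it adds to the alkene.

Step 16
Reactants: 27 6β-hydroxy ester
Product: 28 6-oxo ester (5α-chain; 5β-H)
Conditions: Dess–Martin periodinane, NaHCO3, CH2Cl2, 0 °C to rt
Reagents that add atoms: none
Why: Buffered, non-enolising oxidation of the secondary alcohol gives the C6 ketone without epimerising the adjacent C5 centre.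

Step 17
Reactants: 28 6-oxo ester
Product: 30 enol triflate (C6(OSO2CF3)=C7; 5α-chain), via potassium enolate 29 (not isolated)
Conditions: KN(SiMe3)2 (1.05 equiv), THF, −78 °C; then N-(5-chloropyridin-2-yl)bis(trifluoromethanesulfonimide), −78 °C
Reagents that add atoms: N-(5-chloropyridin-2-yl)bis(trifluoromethanesulfonimide), O=S(=O)(N(c1ccc(Cl)cn1)S(=O)(=O)C(F)(F)F)C(F)(F)F; potassium bis(trimethylsilyl)amide, [K+].C[Si](C)(C)[N-][Si](C)(C)C (potassium in intermediate 29 only)
Why: Kinetic deprotonation takes the unhindered C7 methylene rather than the tertiary, neopentyl-flanked C5–H, and trapping at −78 °C with the reactive pyridyl triflimide prevents equilibration, so C5 keeps its configuration.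

Step 18
Reactants: 30 enol triflate; 31 4,4,5,5-tetramethyl-2-(prop-1-en-2-yl)-1,3,2-dioxaborolane
Product: 32 diene ester (6-isopropenyl; C6=C7; 5α-chain)
Conditions: 31, PdCl2(dppf) (5 mol%), K3PO4, THF/H2O, 50 °C
Reagents that add atoms: none
Why: Suzuki–Miyaura coupling of the enol triflate with the alkenylboronate gives the 2-substituted 1,3-diene with all carbons of the isopropylidene group in place.

Step 19
Reactants: 32 diene ester
Product: 33 isopropylidene ester (C6=CMe2; 5α-chain; 5β-H)
Conditions: H2 (50 atm), (naphthalene)Cr(CO)3 (20 mol%), THF, 45 °C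
Reagents that add atoms: none
Why: The Cr(CO)3 fragment binds the diene in its s-cis form (terminal CH2 next to the ring C7–H) and catalyses 1,4-addition of H2 to the two termini, which leaves the double bond between C6 and the side-chain carbon as the tetrasubstituted isopropylidene and does not touch C5, the ester or the arene.

Step 20
Reactants: 33 isopropylidene ester
Product: 34 isopropylidene acid (hydroquinone dimethyl ether)
Conditions: LiOH, THF/MeOH/H2O, rt; then aq HCl
Reagents that add atoms: lithium hydroxide, [Li+].[OH-]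
Why: Saponification of the ethyl ester is done before the quinone is unmasked, because the quinone would not tolerate hydroxide.

Step 21
Reactants: 34 isopropylidene acid
Product: 35 3-[(1S,2S,4aR,5S,8aR)-1,2,4a-trimethyl-1-[(5-methyl-3,6-dioxocyclohexa-1,4-dien-1-yl)methyl]-6-(propan-2-ylidene)decahydronaphthalen-5-yl]propanoic acid (numbering of this text)
Conditions: (NH4)2Ce(NO3)6, MeCN/H2O, 0 °C
Reagents that add atoms: water, O
Why: Oxidative demethylation of the para-dimethoxyarene by tetravalent cerium gives the para-quinone, the electron-rich arene being oxidised more readily than the tetrasubstituted alkene or the acid at 0 °C.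

Compound list
1 | 4-methoxy-2-methylphenol | COc1ccc(O)c(C)c1 | starting material
2 | 2-iodo-4-methoxy-6-methylphenol | COc1cc(C)c(O)c(I)c1 | intermediate
3 | 1-iodo-2,5-dimethoxy-3-methylbenzene | COc1cc(C)c(OC)c(I)c1 | intermediate
4 | 2-methylprop-2-en-1-ol | C=C(C)CO | starting material
5 | 3-(2,5-dimethoxy-3-methylphenyl)-2-methylpropanal (racemic) | COc1cc(C)c(OC)c(CC(C)C=O)c1 | intermediate
6 | pent-1-en-3-one (ethyl vinyl ketone) | CCC(=O)C=C | starting material
7 | (R)-2-(2,5-dimethoxy-3-methylbenzyl)-2-methyl-5-oxoheptanal (not isolated) | COc1cc(C)c(OC)c(C[C@](C)(C=O)CCC(=O)CC)c1 | intermediate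
8 | (R)-4-(2,5-dimethoxy-3-methylbenzyl)-2,4-dimethylcyclohex-2-en-1-one | COc1cc(C)c(OC)c(C[C@]2(C)C=C(C)C(=O)CC2)c1 | intermediate
9 | allyltrimethylsilane | C=CC[Si](C)(C)C | starting material
10 | acrolein (prop-2-enal) | C=CC=O | starting material
11 | trichlorotitanium enolate of the 3-allyl ketone, allyl trans to arylmethyl (not isolated) | COc1cc(C)c(OC)c(C[C@]2(C)[C@@H](CC=C)C(C)=C(O[Ti](Cl)(Cl)Cl)CC2)c1 | intermediate
12 | (2R,3R,4R)-3-allyl-4-(2,5-dimethoxy-3-methylbenzyl)-2-[(S)-1-hydroxyallyl]-2,4-dimethylcyclohexan-1-one; allyl (on C8a) trans to arylmethyl (C1) and to hydroxyallyl (C4a) | COc1cc(C)c(OC)c(C[C@]2(C)[C@@H](CC=C)[C@](C)([C@@H](O)C=C)C(=O)CC2)c1 | intermediate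
13 | tert-butyldimethylsilyl ether of 12 | COc1cc(C)c(OC)c(C[C@]2(C)[C@@H](CC=C)[C@](C)([C@@H](O[Si](C)(C)C(C)(C)C)C=C)C(=O)CC2)c1 | intermediate
14 | trans-fused bicyclic ketone: C4=O, C6=C7, 5β-OSiMe2tBu, 1β-CH2Ar, 1α-Me, 4aα-Me, 8aβ-H | COc1cc(C)c(OC)c(C[C@]2(C)[C@H]3CC=C[C@H](O[Si](C)(C)C(C)(C)C)[C@]3(C)C(=O)CC2)c1 | intermediate
15 | trimethylsilyl enol ether of 14, C3=C4–OSiMe3 (not isolated) | COc1cc(C)c(OC)c(C[C@]2(C)[C@H]3CC=C[C@H](O[Si](C)(C)C(C)(C)C)[C@]3(C)C(O[Si](C)(C)C)=CC2)c1 | intermediate
16 | bicyclic dienone: C2=C3–C4=O, C6=C7, other groups as in 14 | COc1cc(C)c(OC)c(C[C@]2(C)[C@H]3CC=C[C@H](O[Si](C)(C)C(C)(C)C)[C@]3(C)C(=O)C=C2)c1 | intermediate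
17 | lithium enolate, C3=C4–OLi, 2β-Me (not isolated) | COc1cc(C)c(OC)c(C[C@]2(C)[C@H]3CC=C[C@H](O[Si](C)(C)C(C)(C)C)[C@]3(C)C(O[Li])=C[C@@H]2C)c1 | intermediate
18 | enol triflate: C3=C4–OSO2CF3, 2β-Me, C6=C7, 5β-OSiMe2tBu | COc1cc(C)c(OC)c(C[C@]2(C)[C@H]3CC=C[C@H](O[Si](C)(C)C(C)(C)C)[C@]3(C)C(OS(=O)(=O)C(F)(F)F)=C[C@@H]2C)c1 | intermediate
19 | trans-decalin silyl ether: 5β-OSiMe2tBu, 2β-Me, 1β-CH2Ar, 1α-Me, 4aα-Me, 8aβ-H | COc1cc(C)c(OC)c(C[C@]2(C)[C@H]3CCC[C@H](O[Si](C)(C)C(C)(C)C)[C@]3(C)CC[C@@H]2C)c1 | intermediate
20 | trans-decalin-5β-ol, other groups as in 19 | COc1cc(C)c(OC)c(C[C@]2(C)[C@H]3CCC[C@H](O)[C@]3(C)CC[C@@H]2C)c1 | intermediate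
21 | trans-decalin-5-one, other groups as in 19 | COc1cc(C)c(OC)c(C[C@]2(C)[C@H]3CCCC(=O)[C@]3(C)CC[C@@H]2C)c1 | intermediate
22 | potassium enolate, C5(OK)=C6 (not isolated) | COc1cc(C)c(OC)c(C[C@]2(C)[C@H]3CCC=C(O[K])[C@]3(C)CC[C@@H]2C)c1 | intermediate
23 | enol triflate, C5(OSO2CF3)=C6 | COc1cc(C)c(OC)c(C[C@]2(C)[C@H]3CCC=C(OS(=O)(=O)C(F)(F)F)[C@]3(C)CC[C@@H]2C)c1 | intermediate
24 | (3-ethoxy-3-oxopropyl)zinc bromide | CCOC(=O)CC[Zn]Br | starting material
25 | ethyl 3-(octalin-5-yl)propanoate, C5=C6, 2β-Me, 1β-CH2Ar, 1α-Me, 4aα-Me, 8aβ-H | COc1cc(C)c(OC)c(C[C@]2(C)[C@H]3CCC=C(CCC(=O)OCC)[C@]3(C)CC[C@@H]2C)c1 | intermediate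
26 | alkylborane, 6β-BH2, 5β-H, 5α-chain (not isolated) | COc1cc(C)c(OC)c(C[C@]2(C)[C@H]3CC[C@H](B)[C@@H](CCC(=O)OCC)[C@]3(C)CC[C@@H]2C)c1 | intermediate
27 | 6β-hydroxy ester, 5α-chain, 5β-H | COc1cc(C)c(OC)c(C[C@]2(C)[C@H]3CC[C@H](O)[C@@H](CCC(=O)OCC)[C@]3(C)CC[C@@H]2C)c1 | intermediate
28 | 6-oxo ester, 5α-chain, 5β-H | COc1cc(C)c(OC)c(C[C@]2(C)[C@H]3CCC(=O)[C@@H](CCC(=O)OCC)[C@]3(C)CC[C@@H]2C)c1 | intermediate
29 | potassium enolate, C6(OK)=C7 (not isolated) | COc1cc(C)c(OC)c(C[C@]2(C)[C@H]3CC=C(O[K])[C@@H](CCC(=O)OCC)[C@]3(C)CC[C@@H]2C)c1 | intermediate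
30 | enol triflate, C6(OSO2CF3)=C7, 5α-chain | COc1cc(C)c(OC)c(C[C@]2(C)[C@H]3CC=C(OS(=O)(=O)C(F)(F)F)[C@@H](CCC(=O)OCC)[C@]3(C)CC[C@@H]2C)c1 | intermediate
31 | 4,4,5,5-tetramethyl-2-(prop-1-en-2-yl)-1,3,2-dioxaborolane | CC(=C)B1OC(C)(C)C(C)(C)O1 | starting material
32 | diene ester, 6-isopropenyl, C6=C7, 5α-chain | COc1cc(C)c(OC)c(C[C@]2(C)[C@H]3CC=C(C(C)=C)[C@@H](CCC(=O)OCC)[C@]3(C)CC[C@@H]2C)c1 | intermediate
33 | isopropylidene ester, C6=CMe2, 5α-chain, 5β-H | COc1cc(C)c(OC)c(C[C@]2(C)[C@H]3CCC(=C(C)C)[C@@H](CCC(=O)OCC)[C@]3(C)CC[C@@H]2C)c1 | intermediate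
34 | isopropylidene acid (hydroquinone dimethyl ether) | COc1cc(C)c(OC)c(C[C@]2(C)[C@H]3CCC(=C(C)C)[C@@H](CCC(=O)O)[C@]3(C)CC[C@@H]2C)c1 | intermediate
35 | 3-[(1S,2S,4aR,5S,8aR)-1,2,4a-trimethyl-1-[(5-methyl-3,6-dioxocyclohexa-1,4-dien-1-yl)methyl]-6-(propan-2-ylidene)decahydronaphthalen-5-yl]propanoic acid | CC1=CC(=O)C=C(C[C@]2(C)[C@H]3CCC(=C(C)C)[C@@H](CCC(=O)O)[C@]3(C)CC[C@@H]2C)C1=O | target

Total step count: 21
Longest linear sequence: 21 steps (1 to 35)

Steps most likely to fail

Step 5. The allylsilane may discriminate poorly between the two faces of C8a, because methyl and arylmethyl on C1 differ only moderately in size. The titanium enolate may also be lost by protonation, or acrolein may be consumed by oligomerisation or allylation before the aldol takes place. The fallback separates the two bond formations. It sets out from 8: conjugate allylation with allyltrimethylsilane under catalysis by HN(SO2CF3)2 (which forms the silyl triflimide in the flask) in CH2Cl2 at −78 °C should give the trimethylsilyl enol ether F1, which is isolated and freed of any C8a epimer. A separate Mukaiyama aldol addition of F1 to acrolein with BF3·OEt2 in CH2Cl2 at −78 °C then returns to the route at 12.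

Step 4. The enamine of an aldehyde whose α-substituents are methyl and arylmethyl may form as a mixture of geometries, which would erode the enantioselectivity of the Michael addition. The fallback gives up catalytic induction. It sets out from 5: condensation with pyrrolidine (toluene, water separator) gives the pyrrolidine enamine F2. Stork enamine annulation with ethyl vinyl ketone, then AcOH/NaOAc/H2O at reflux, gives the racemic enone F3. Preparative chromatography on a chiral stationary phase (cellulose tris(3,5-dimethylphenylcarbamate)) then separates the (R)-enone from the (S)-enone F4, which is set aside. The route is rejoined at 8.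

Step 19. The chromium catalyst may be withdrawn by transfer of the Cr(CO)3 fragment to the electron-rich arene, or it may isomerise the diene by hydrogen shift instead of adding H2. The fallback replaces catalytic hydrogenation by dissolving-metal 1,4-reduction on the carboxylate. It sets out from 32: saponification (LiOH, THF/MeOH/H2O) gives the diene acid F5. Reduction of its lithium salt with Li in liquid NH3/THF at −78 °C (no alcohol, NH4Cl quench) should add hydrogen to the terminal CH2 and to C7, the allyl anion being protonated at the less substituted ring carbon. This returns to the route at 34.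

Further compounds
F1 | step 5 | trimethylsilyl enol ether of (3R,4R)-3-allyl-4-(2,5-dimethoxy-3-methylbenzyl)-2,4-dimethylcyclohexanone | COc1cc(C)c(OC)c(C[C@]2(C)[C@@H](CC=C)C(C)=C(O[Si](C)(C)C)CC2)c1
F2 | step 4 | 1-[3-(2,5-dimethoxy-3-methylphenyl)-2-methylprop-1-en-1-yl]pyrrolidine | COc1cc(C)c(OC)c(CC(C)=CN2CCCC2)c1
F3 | step 4 | racemic 4-(2,5-dimethoxy-3-methylbenzyl)-2,4-dimethylcyclohex-2-en-1-one | COc1cc(C)c(OC)c(CC2(C)C=C(C)C(=O)CC2)c1
F4 | step 4 | (S)-4-(2,5-dimethoxy-3-methylbenzyl)-2,4-dimethylcyclohex-2-en-1-one | COc1cc(C)c(OC)c(C[C@@]2(C)C=C(C)C(=O)CC2)c1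
F5 | step 19 | diene acid, 6-isopropenyl, C6=C7, 5α-(2-carboxyethyl) | COc1cc(C)c(OC)c(C[C@]2(C)[C@H]3CC=C(C(C)=C)[C@@H](CCC(=O)O)[C@]3(C)CC[C@@H]2C)c1
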